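**Assumptions (one line each):** Genipin is taken as a commercial chiral‑pool starting material (it already has the C5/C9 configuration of the target). Iridoid numbering is used throughout: C1 acetal, C3=C4, C5/C9 ring fusion, C10 = former CH2OH carbon, C11/C12 = lactone α‑C and C=O, C13 = benzylidene CH; "β" = the face of H‑5/H‑9. The route is designed from first principles and has not been run.

## Retrosynthetic overview
1. Prismatomerin ⇐ aldol condensation (C11=C13) of the tetracyclic lactone 8 with a protected 4‑hydroxybenzaldehyde.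
2. 8 ⇐ intramolecular oxa‑Michael addition of the C1 lactol onto spiro‑butenolide 7; this closes the bridging tetrahydrofuran acetal and fixes C1 and C10.
3. 7 ⇐ Bestmann ylide addition/intramolecular Wittig on the tertiary α‑hydroxy aldehyde 5 (lactone ring).
4. 5 ⇐ genipin by β‑epoxidation, selenide opening and selenoxide elimination (C8–O set, alkene moved to C6=C7), then oxidation of C10.
5. Ring order: cyclopenta[c]pyran (from genipin) → spiro‑butenolide → THF acetal ring; the arylidene goes on last.

## Route

**Step 1**
Reactants: 1 genipin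
Product: 2 (1R)‑1‑O‑methylgenipin
Conditions: MeOH, PPTS (cat.), rt
Reagents that add atoms: methanol, CO
Why: Fischer‑type acetalisation through the C1 oxocarbenium ion masks the lactol against borohydride and base; the C1 configuration (drawn as in genipin, anomeric mixture acceptable) is irrelevant because C1 is re‑formed in step 6.

**Step 2**
Reactants: 2
Product: 3 7β,8β‑epoxide of 2
Conditions: mCPBA, NaHCO3, CH2Cl2, 0 °C
Reagents that add atoms: mCPBA, OOC(=O)c1cccc(Cl)c1
Why: Prilezhaev epoxidation of the only electron‑rich alkene (C3=C4 is a deactivated β‑alkoxyacrylate); attack on the convex β‑face of the cis‑fused bicycle should set the C8–O bond β (cis to H‑9).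

**Step 3**
Reactants: 3
Product: 4 8β‑hydroxy‑Δ6,7 diol (8‑OH tertiary, 10‑OH primary)
Conditions: (PhSe)2, NaBH4, EtOH, rt to 50 °C; then 30% H2O2, pyridine, THF, 0 °C to rt
Reagents that add atoms: none (PhSe is introduced and expelled within the step)
Why: Sharpless–Lauer epoxide‑to‑allylic‑alcohol transposition: PhSe⁻ opens the epoxide by SN2 at the less hindered C7, and selenoxide syn‑elimination can only use a C6–H (C8 is quaternary); the C8–O bond is never broken, so C8 keeps its configuration.

**Step 4**
Reactants: 4
Product: 5 8β‑hydroxy‑10‑aldehyde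
Conditions: SO3·pyridine, DMSO, i‑Pr2NEt, CH2Cl2, 0 °C; used crude
Reagents that add atoms: none
Why: Parikh–Doering oxidation takes the primary alcohol only; the tertiary allylic OH is inert and the quaternary α‑carbon cannot epimerise or conjugate.

**Step 5**
Reactants: 5; 6 (triphenylphosphoranylidene)ketene (Bestmann ylide)
Product: 7 spiro‑butenolide (C8–O–C12(=O)–C11H=C10H), C1–OMe retained
Conditions: toluene, 80 °C
Reagents that add atoms: Ph3P=C=C=O, O=C=C=P(c1ccccc1)(c1ccccc1)c1ccccc1 (supplies C11, C12 and the carbonyl O)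
Why: Bestmann domino: the tertiary OH adds to the ketene to give an ester‑stabilised ylide, which closes by intramolecular Wittig reaction onto the adjacent aldehyde; no stereocentre is touched.

**Step 6**
Reactants: 7
Product: 8 tetracyclic lactone (the prismatomerin core with C11H2)
Conditions: 1 M HCl, THF/H2O, rt to 40 °C; then DBU (0.2 equiv), CH2Cl2, rt
Reagents that add atoms: water, O (its oxygen becomes the bridging C1–O–C10 oxygen)
Why: Acetal hydrolysis gives the mutarotating lactol, whose α‑OH adds 5‑exo‑trig (oxa‑Michael) to C10 of the butenolide; only the cis‑fused arrangement is geometrically possible, so C1 and C10 are set by the existing C8/C9 centres.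

**Step 7**
Reactants: 8; 9 4‑(tert‑butyldimethylsilyloxy)benzaldehyde
Product: 10 aldol adduct (C11–CH(OH)Ar, diastereomer mixture at C11/C13)
Conditions: LiHMDS added to 8 + 9 (in‑situ trap), THF, −78 °C; AcOH quench at −78 °C
Reagents that add atoms: 4‑(TBSO)benzaldehyde, O=Cc1ccc(O[Si](C)(C)C(C)(C)C)cc1
Why: Lithium lactone‑enolate aldol addition; trapping at −78 °C outruns β‑alkoxide elimination, and the new C11/C13 centres are destroyed in step 8.

**Step 8**
Reactants: 10
Product: 11 O‑TBS‑prismatomerin ((E)‑arylidene)
Conditions: MsCl, Et3N, CH2Cl2, 0 °C; then DBU, rt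
Reagents that add atoms: none
Why: Mesylation and E1cB elimination give the thermodynamically preferred E‑arylidene lactone (aryl anti to the lactone C=O); any ring‑opened butenolide mesylate would re‑close by SN2′ to the same product.

**Step 9**
Reactants: 11
Product: 12 prismatomerin
Conditions: TBAF, AcOH, THF, 0 °C
Reagents that add atoms: none
Why: Buffered fluoride desilylation of the aryl silyl ether; the acetals, lactone, methyl ester and arylidene are untouched.

## Compound list
1 | genipin, methyl (1R,4aS,7aS)‑1‑hydroxy‑7‑(hydroxymethyl)‑1,4a,5,7a‑tetrahydrocyclopenta[c]pyran‑4‑carboxylate | COC(=O)C1=CO[C@@H](O)[C@@H]2C(CO)=CC[C@H]12 | starting material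
2 | (1R)‑1‑O‑methylgenipin | COC(=O)C1=CO[C@@H](OC)[C@@H]2C(CO)=CC[C@H]12 | intermediate
3 | 7β,8β‑epoxy‑7,8‑dihydro‑1‑O‑methylgenipin | COC(=O)C1=CO[C@@H](OC)[C@@H]2[C@@]3(CO)O[C@H]3C[C@H]12 | intermediate
4 | methyl 7β‑hydroxy‑7‑(hydroxymethyl)‑1‑methoxy‑1,4a,7,7a‑tetrahydrocyclopenta[c]pyran‑4‑carboxylate (8β‑OH, Δ6,7) | COC(=O)C1=CO[C@@H](OC)[C@@H]2[C@](O)(CO)C=C[C@H]12 | intermediate
5 | methyl 7‑formyl‑7β‑hydroxy‑1‑methoxy‑1,4a,7,7a‑tetrahydrocyclopenta[c]pyran‑4‑carboxylate | COC(=O)C1=CO[C@@H](OC)[C@@H]2[C@](O)(C=O)C=C[C@H]12 | intermediate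
6 | (triphenylphosphoranylidene)ketene (Bestmann ylide) | O=C=C=P(c1ccccc1)(c1ccccc1)c1ccccc1 | starting material
7 | spiro[cyclopenta[c]pyran‑7,2′‑furan]‑5′‑one butenolide (lactone O on the β‑face of C8, 1‑OMe, 4‑CO2Me) | COC(=O)C1=CO[C@@H](OC)[C@@H]2[C@@]3(OC(=O)C=C3)C=C[C@H]12 | intermediate
8 | de(4‑hydroxybenzylidene)prismatomerin (tetracyclic bis‑acetal lactone, C11H2) | COC(=O)C1=CO[C@@H]2O[C@H]3CC(=O)O[C@]34C=C[C@H]1[C@H]24 | intermediate
9 | 4‑(tert‑butyldimethylsilyloxy)benzaldehyde | O=Cc1ccc(O[Si](C)(C)C(C)(C)C)cc1 | starting material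
10 | 11‑[(4‑TBSO‑phenyl)(hydroxy)methyl] lactone (aldol adduct, C11/C13 mixture) | COC(=O)C1=CO[C@@H]2O[C@H]3C(C(O)c5ccc(O[Si](C)(C)C(C)(C)C)cc5)C(=O)O[C@]34C=C[C@H]1[C@H]24 | intermediate
11 | O‑TBS‑prismatomerin | COC(=O)C1=CO[C@@H]2O[C@H]3/C(=C\c4ccc(O[Si](C)(C)C(C)(C)C)cc4)C(=O)O[C@]34C=C[C@H]1[C@H]24 | intermediate
12 | prismatomerin | COC(=O)C1=CO[C@@H]2O[C@H]3/C(=C\c4ccc(O)cc4)C(=O)O[C@]34C=C[C@H]1[C@H]24 | target

## Summary
Total steps: 9. Longest linear sequence: 9 (from genipin).

Three steps most likely to fail, each with a fallback that changes the approach: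

1. **Steps 2–3 (C8 oxygenation with alkene transposition).** Risks: α‑face epoxidation would give the wrong C8 epimer; PhSe⁻ could trigger Payne rearrangement of the epoxy alcohol or add at C3 of the β‑alkoxyacrylate. Fallback: singlet‑oxygen Schenck ene reaction on 2 (TPP, O2, hν; then PPh3), which should attack the convex face suprafacially, abstract H‑6β and place oxygen on C8β to give 4 in one step.
2. **Step 5 (Bestmann lactonisation).** Risks: the hindered tertiary alcohol adds slowly, and the α‑hydroxy aldehyde may undergo α‑ketol rearrangement on heating. Fallback: methylenate 5 (Ph3P=CH2) to the 8‑vinyl carbinol, acryloylate the tertiary OH, and close the butenolide 7 by ring‑closing metathesis (Grubbs II).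
3. **Step 7 (aldol on the closed lactone).** Risk: the enolate of 8 can expel the C10 alkoxide (retro‑oxa‑Michael), and the lactol then unravels. Fallback: form the C11–C13 bond before the acetal ring. Add Me2AlSPh to butenolide 7 with aldol trapping by 9, oxidise and eliminate the sulfoxide to the α‑(aryl‑hydroxymethyl)butenolide, then use mild acid to hydrolyse the C1 acetal and cyclise by SN2′ with loss of the C13 oxygen, giving the E‑arylidene lactone directly.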